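The leftover substrate of the eta flask, 43.2 % at 0.500 h and 10.4 % at 1.33 h, shrinks by these two readings at 1.72 h⁻¹, and this is the top rung of a ladder of three rates read from the runs.

| setting | eta | alpha | flask |
|---|---|---|---|
| substrate | 0.020 M | 0.040 M | 0.020 M |
| gas | 1.8 mM (held) | 1.8 mM (held) | 1.8 mM (held) |
| remark | the very flask that is asked about, followed so far | run made earlier |  |
| time |  |  | 50 h |

- eta (time / h: double product / %, substrate / %): 0.500: 2.2, 43.2; 1.33: 9.5, 10.4; 2.50: 21.0, 2.4; 4.00: 30.9, 0.6
- alpha (time / h: double product / %, substrate / %): 12.0: 67.9, 2.0; 25.0: 76.6, 0; 40.0: 70.7, 0.3; 48.0: 64.8, 1.7

(standard deviation of a reading: 1 percentage point)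

- at the start none of reagent is dissolved
- candidate steps: double product -> over-reaction product; 2 reagent -> self-condensation product; reagent + single product -> double product; substrate + reagent -> single product; gas <-> reagent

1. the best time, 50 h at the latest, for double product
2. the amount of double product, in percent of the substrate charged, at that time
3. the first time at which double product reaches 39 %, in the same percent

I read that first rate as pseudo-first-order, with the reagent held steady by the gas, so one turnover of substrate in the eta flask takes 0.583 h. On the second rung single product becomes double product. At 4.00 h the eta readings leave 68.5 % of the charge as single product if over-reaction is still small, and counting turnovers from the end of that lag gives 0.111 h⁻¹, slower than the top rung. On the lowest rung the alpha run, at twice the charge, falls from 70.7 % at 40.0 h to 64.8 % at 48.0 h, which reads as a loss of double product at 0.0109 h⁻¹, slower again, and I carry it to the eta flask on the assumption that the charge does not change it.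

The quantity to carry is the turnover ratio, the turnovers of making double product per turnover of losing it, 10.2. In the eta flask, gain over loss of double product is this ratio times single product over double product, so the peak stands where that gain over loss equals one. My reckoning puts it at 23.8 h with 77.6 %, and puts 39 % at 5.05 h.

The forecast, holding that “rate constants should carry between charges”, names 23 h, 77.5 % and 5.3 h, so its peak stands earlier and its 39 % later than in my reckoning.

The eta flask peaks at 22.6 h with 77.7 % of double product and reaches 39 % at 4.99 h.

    double product → over-reaction product (k = 3.19 × 10⁻⁶ s⁻¹)
    2 reagent → self-condensation product (k = 0.139 M⁻¹ s⁻¹)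
    reagent + single product → double product (k = 0.0181 M⁻¹ s⁻¹)
    substrate + reagent → single product (k = 0.264 M⁻¹ s⁻¹)
    gas ⇌ reagent, rate k5*(csat - [reagent]) (kL = 0.495 s⁻¹)

At 22.6 h the eta flask holds 7.61 % of single product against 77.7 % of double product, and the turnover ratio turns these into a gain over loss of 0.999, the peak condition. The neighbour flask stopped at 12 h holds 26.4 % of single product against 68.0 % of double product, which gives 3.96, above one, gain still ahead of loss, with a highest amount so far in that flask of 68.0 %.

Readings and results come from a simulation for substances that don't exist, and the scatter is random.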